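Count the amounts first: 0.10 M of starting material takes up as much partner on its way through intermediate A (with second reagent) and intermediate B (with third reagent) to target, which leaves a surplus of 0.0500 M out of 0.150 M of partner, and partner also attacks target to give over-reaction product.

| flask | starting material | partner | second reagent | third reagent | time | remark |
|---|---|---|---|---|---|---|
| larch | 0.10 M | 0.150 M | 0.105 M | 0.150 M | 15 min | a closed flask charged with all of it at once and left for 15 min |
| maple | 0.10 M | 0.150 M | 0.105 M | 0.150 M |  | a single well-mixed tank run continuously and read at steady state, 15 min in it on average |
| alder | 0.10 M | 0.150 M | 0.105 M | 0.150 M |  | a single well-mixed tank run continuously and read at steady state, 75.0 min in it on average |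
| birch | 0.10 M (fed, over 15.0 min) | 0.150 M | 0.105 M | 0.150 M | 15 min | all but starting material at the start; starting material goes in evenly over 15.0 min, the run ends at 15 min |

* the set-up with the highest share of target in all that became target or over-reaction product, at the outlet or at the end ("none" if the first two lie within 2 percentage points) (larch / maple / alder / birch / none)
* share of target in all that became target or over-reaction product, at the outlet or at the end, larch
* share of target in all that became target or over-reaction product, at the outlet or at the end, maple
* share of target in all that became target or over-reaction product, at the outlet or at the end, alder
* share of target in all that became target or over-reaction product, at the outlet or at the end, birch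

- the stated concentrations are those of everything mixed, before any reaction; amounts are the same in each set-up
- the feed brings no volume worth counting
- run time (larch): 15 min

    starting material + partner → intermediate A (k1 = 0.133 M⁻¹ s⁻¹)
    second reagent + intermediate A → intermediate B (k2 = 2.45 M⁻¹ s⁻¹)
    third reagent + intermediate B → target (k3 = 0.00724 M⁻¹ s⁻¹)
    starting material → decomposition product (k4 = 6.31 × 10⁻⁶ s⁻¹)
    partner + target → over-reaction product (k5 = 0.154 M⁻¹ s⁻¹)
    intermediate A → decomposed reagent (k6 = 0.0177 s⁻¹)

Multiply the surplus by 0.154 M⁻¹ s⁻¹ to get the turnover rate of target at surplus partner, 0.462 min⁻¹, a pseudo-first-order loss, and count turnovers as k5·[partner]·time.

Start with maple, where a target molecule either leaves or is lost, so the share is one over one plus the turnovers. Go on to larch, where the third step turns over 0.977 times, so that a charge counted wholly as intermediate B from the start, with third reagent held as charged, gives 0.0624 M through that step, more than the surplus, though this count runs high, since the charge needs time to reach intermediate B and third reagent falls. Let partner in larch therefore fall below the surplus as the run goes on, take its mean roughly at half the surplus, and for steady making use the share (1 − e^−N)/N, with N the turnovers. In birch, let the making ramp up with the dose, so that the share is 2 divided by the turnovers, and read partner over the later half of the dose, 0.0750 M.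

The weak link is alder, where the surplus gives 34.6 turnovers. The third step turns over 4.89 times there, so, with the whole charge counted as intermediate B and third reagent held as charged, 0.0830 M passes that step, more than the surplus, and the surplus is a poor estimate of partner in alder. Reforge it: let over-reaction consume the surplus, so that starting material and partner stand equal at a, and balance the first step in alder, k1·a²·τ = the amount converted, taken roughly as the charged [starting material], which gives 0.0129 M.

| Set-up | [partner] taken | Turnovers | Share reckoned |
|---|---|---|---|
| larch | 0.0250 M | 3.46 | 28.0% |
| maple | 0.0500 M | 6.93 | 12.6% |
| alder | 0.0129 M | 8.96 | 10.0% |
| birch | 0.0750 M | 10.4 | 19.2% |

Expect larch to come first.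

The forecast also chose larch, with 24% for larch, 15% for maple, 10% for alder and 21% for birch, lower than my larch and higher than my maple, holding that “the share is set by how much partner remains as target forms”.

The simulation gives larch as best, with 24.0% for larch, 14.9% for maple, 10.1% for alder and 19.8% for birch, so my larch stands 4 percentage points high.

Now stop larch early, at 4.0 min, as the neighbouring flask does, where partner reads 34.0% of its charge, or 0.0510 M, about the surplus. Use the full turnover rate, which gives 1.85 turnovers, and the steady-making share becomes 45.6%. That flask reads 45.3%, with 6.16% of the starting material as target and 7.43% as over-reaction product.

Its constants were chosen freely; the rest is arithmetic.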